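**Retrosynthetic overview**
- Last bond: the interflavanyl C4–C8 bond, cut to the C4 benzylic cation of the 2,3-trans flavan-3,4-diol leucorobinetinidin and C8 of intact (+)-catechin. Attack anti to the 3-OH gives the 4alpha linkage.
- The diol comes from (+)-dihydrorobinetin by hydride reduction and is ionised in the same flask as the coupling.
- Ring C of the upper unit, the only ring built, is cut at O1–C2 and C3–O back to an unprotected 2'-hydroxychalcone. One-flask chiral-dioxirane epoxidation, then 6-endo closure by the 2'-phenoxide at C-beta, sets C2 and C3.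
- The chalcone is cut at C-alpha=C-beta to 4'-benzyloxy-2'-hydroxyacetophenone and 3,4,5-tris(benzyloxy)benzaldehyde (aldol condensation).
- Ring order: rings A and B of the upper unit and all three catechin rings are bought; ring C of the upper unit is closed in step 2; the two flavan units are joined last.

Assumption: 1 and 2 are bought as such (each is otherwise one benzylation away from 2,4-dihydroxyacetophenone or 3,4,5-trihydroxybenzaldehyde), and the L-fructose-derived ketone catalyst of step 2 is bought or made from L-sorbose, its preparation not being counted.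

**Step 1**
Reactants: 1 1-[4-(benzyloxy)-2-hydroxyphenyl]ethan-1-one (4'-benzyloxy-2'-hydroxyacetophenone); 2 3,4,5-tris(benzyloxy)benzaldehyde
Product: 3 (E)-1-[4-(benzyloxy)-2-hydroxyphenyl]-3-[3,4,5-tris(benzyloxy)phenyl]prop-2-en-1-one
Conditions: KOH (50% aq.), EtOH/THF, rt, 24–48 h; then dilute HCl to pH 5
Reagents that add atoms: none
Why: Claisen–Schmidt (crossed aldol) condensation of the acetophenone enolate with the non-enolisable aldehyde, followed by E1cB dehydration, gives the conjugated E-enone under thermodynamic control; the benzyl ethers are inert to base, the open chalcone is the stable form in strong base, and no stereocentre is formed.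

**Step 2**
Reactants: 3 (E)-1-[4-(benzyloxy)-2-hydroxyphenyl]-3-[3,4,5-tris(benzyloxy)phenyl]prop-2-en-1-one
Product: 5 (2R,3R)-7-(benzyloxy)-3-hydroxy-2-[3,4,5-tris(benzyloxy)phenyl]-2,3-dihydro-4H-chromen-4-one (tetra-O-benzyl-(+)-dihydrorobinetin), via epoxychalcone 4 (not isolated)
Conditions: L-fructose-derived Shi ketone (1,2:4,5-di-O-isopropylidene-beta-L-erythro-2,3-hexodiulo-2,6-pyranose, 30 mol% in two portions), KHSO5 (as 2KHSO5·KHSO4·K2SO4), K2CO3, nBu4NHSO4, MeCN/dimethoxymethane/aq. Na2B4O7 buffer (pH about 10), 0 °C; then Na2S2O3, rt, 1 h; recrystallise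
Reagents that add atoms: potassium peroxymonosulfate KHSO5, [K+].[O-]S(=O)(=O)OO
Why: Proposed new method: the dioxirane made in the flask from the ketone and KHSO5 transfers one oxygen atom to the E-enone through the usual spiro transition state, and because the D-fructose-derived ketone gives (2S,3R)-glycidates from trans-cinnamates its mirror image should give the (alphaR,betaS)-epoxide 4, while the 2'-OH is spared because it is tied up in the hydrogen bond to the carbonyl; at pH 10 the 2'-phenoxide then opens the epoxide 6-endo at the benzylic C-beta in an SN2 step with inversion, which turns C-beta (S) into C2 (R) and carries C-alpha over unchanged as C3 (R), so that both stereocentres and the 2,3-trans relation come from the one oxygen transfer, in a one-flask copy of the chalcone-to-flavanone ring closure and C3 hydroxylation of the biosynthesis; the closest known reaction types are the Shi asymmetric epoxidation of trans-enones and cinnamates, the dimethyldioxirane epoxidation of unprotected 2'-hydroxychalcones and the base-induced closure of their epoxides to trans-3-hydroxyflavanones (the epoxide pathway of the Algar–Flynn–Oyamada reaction).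

**Step 3**
Reactants: 5 (2R,3R)-7-(benzyloxy)-3-hydroxy-2-[3,4,5-tris(benzyloxy)phenyl]-2,3-dihydro-4H-chromen-4-one
Product: 6 (2R,3R)-3,7-dihydroxy-2-(3,4,5-trihydroxyphenyl)-2,3-dihydro-4H-chromen-4-one ((+)-dihydrorobinetin)
Conditions: H2 (1 atm), Pd/C (10%), EtOAc/MeOH, rt; filtered under argon
Reagents that add atoms: none
Why: Catalytic hydrogenolysis cleaves the four aryl benzyl ethers (to toluene) much faster than the electron-rich aryl ketone is reduced at 1 atm in neutral solvent, and neither stereocentre is touched.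

**Step 4**
Reactants: 6 (+)-dihydrorobinetin; 7 (+)-catechin, (2R,3S)-2-(3,4-dihydroxyphenyl)-3,4-dihydro-2H-chromene-3,5,7-triol (4 equiv)
Product: 10 robinetinidol-(4alpha,8)-catechin [upper unit 2R,3S,4S; lower unit 2R,3S], via leucorobinetinidin 8 (not isolated), via C4 benzylic cation 9 (not isolated)
Conditions: NaBH4, EtOH, 0 °C to rt, argon; then 7, aq. HCl to 0.1 M, rt, 6–18 h; Sephadex LH-20 (EtOH)
Reagents that add atoms: none
Why: NaBH4 reduces the C4 ketone (a bench copy of dihydroflavonol reductase) to the 2,3-trans-3,4-trans diol 8, whose C4–OH ionises in dilute acid to cation 9 (stabilised by the para 7-OH and by O1, i.e. a protonated quinone methide), and C8 of the phloroglucinol ring of catechin adds to the face anti to the 3-OH to set the 3,4-trans (4alpha) C4 centre in a biomimetic SN1 Friedel–Crafts-type condensation; the 5-deoxy C4–aryl bond is acid-stable so C4 is not scrambled, and the minor 4beta,8 and 4alpha,6 isomers are removed on the column.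

**Compound list**
1 | 1-[4-(benzyloxy)-2-hydroxyphenyl]ethan-1-one (4'-benzyloxy-2'-hydroxyacetophenone) | CC(=O)c1ccc(OCc2ccccc2)cc1O | starting material
2 | 3,4,5-tris(benzyloxy)benzaldehyde | O=Cc1cc(OCc2ccccc2)c(OCc2ccccc2)c(OCc2ccccc2)c1 | starting material
3 | (E)-1-[4-(benzyloxy)-2-hydroxyphenyl]-3-[3,4,5-tris(benzyloxy)phenyl]prop-2-en-1-one | O=C(/C=C/c1cc(OCc2ccccc2)c(OCc2ccccc2)c(OCc2ccccc2)c1)c1ccc(OCc2ccccc2)cc1O | intermediate
4 | [4-(benzyloxy)-2-hydroxyphenyl][(2R,3S)-3-[3,4,5-tris(benzyloxy)phenyl]oxiran-2-yl]methanone (trans-epoxide, alphaR,betaS) | O=C([C@@H]1O[C@H]1c1cc(OCc2ccccc2)c(OCc2ccccc2)c(OCc2ccccc2)c1)c1ccc(OCc2ccccc2)cc1O | intermediate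
5 | (2R,3R)-7-(benzyloxy)-3-hydroxy-2-[3,4,5-tris(benzyloxy)phenyl]-2,3-dihydro-4H-chromen-4-one (2,3-trans) | O=C1c2ccc(OCc3ccccc3)cc2O[C@H](c2cc(OCc3ccccc3)c(OCc3ccccc3)c(OCc3ccccc3)c2)[C@H]1O | intermediate
6 | (+)-dihydrorobinetin, (2R,3R)-3,7-dihydroxy-2-(3,4,5-trihydroxyphenyl)-2,3-dihydro-4H-chromen-4-one | O=C1c2ccc(O)cc2O[C@H](c2cc(O)c(O)c(O)c2)[C@H]1O | intermediate
7 | (+)-catechin, (2R,3S)-2-(3,4-dihydroxyphenyl)-3,4-dihydro-2H-chromene-3,5,7-triol | Oc1cc(O)c2c(c1)O[C@H](c1ccc(O)c(O)c1)[C@@H](O)C2 | starting material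
8 | (+)-leucorobinetinidin, (2R,3S,4R)-2-(3,4,5-trihydroxyphenyl)-3,4-dihydro-2H-chromene-3,4,7-triol (2,3-trans-3,4-trans) | Oc1ccc2c(c1)O[C@H](c1cc(O)c(O)c(O)c1)[C@@H](O)[C@@H]2O | intermediate
9 | (2R,3S)-3,7-dihydroxy-2-(3,4,5-trihydroxyphenyl)-3,4-dihydro-2H-chromen-4-ylium (C4 cation, O-protonated quinone methide) | Oc1ccc2c(c1)O[C@H](c1cc(O)c(O)c(O)c1)[C@@H](O)[CH+]2 | intermediate
10 | robinetinidol-(4alpha,8)-catechin (upper unit 2R,3S,4S, 2,3-trans-3,4-trans; C4 bonded to C8 of (2R,3S)-catechin) | Oc1ccc2c(c1)O[C@H](c1cc(O)c(O)c(O)c1)[C@@H](O)[C@@H]2c1c(O)cc(O)c2c1O[C@H](c1ccc(O)c(O)c1)[C@@H](O)C2 | target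

**Step count**
Total steps: 4. Longest linear sequence: 4 (1 → 3 → 5 → 6 → 10).

**Three steps most likely to fail**

Step 2 is the highest risk. The enone may be epoxidised too slowly for the ketone catalyst to survive, the ee may be only moderate, or the phenoxide form of 3 may be oxidised or close to the flavanone at pH 10. The fallback sets out from 3 and comes back at 5; it masks the phenol and changes from an electrophilic to a nucleophilic oxidant. Silylation of 3 (TIPSOTf, 2,6-lutidine, CH2Cl2, 0 °C) gives (E)-1-[4-(benzyloxy)-2-[(triisopropylsilyl)oxy]phenyl]-3-[3,4,5-tris(benzyloxy)phenyl]prop-2-en-1-one F1. Juliá–Colonna epoxidation (poly-L-leucine, urea–H2O2, DBU, THF, rt), in which the hydroperoxide adds inside the peptide helix and the L-polymer gives the alphaR,betaS sense, gives [4-(benzyloxy)-2-[(triisopropylsilyl)oxy]phenyl][(2R,3S)-3-[3,4,5-tris(benzyloxy)phenyl]oxiran-2-yl]methanone F2. TBAF (THF, 0 °C) then frees the phenoxide, which closes 6-endo at C-beta with inversion to give 5.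

Step 4 is the next risk. Catechin can be attacked at C6 as well as C8, the 4beta isomer forms alongside the 4alpha one, and the product can condense further to trimers.

Step 3 is the third risk. The aryl ketone of 5 may be over-reduced on Pd, and the freed pyrogallol ring of 6 is air-sensitive. The fallback sets out from 5 (and uses 7) and comes back at 10; it keeps all phenols benzylated until after the coupling, so no ketone is present when the benzyl ethers come off.
- Reduction of 5 (NaBH4, THF/EtOH, 0 °C) gives (2R,3S,4R)-7-(benzyloxy)-2-[3,4,5-tris(benzyloxy)phenyl]-3,4-dihydro-2H-chromene-3,4-diol F3.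
- Benzylation of 7 (BnBr, K2CO3, DMF) gives (2R,3S)-5,7-bis(benzyloxy)-2-[3,4-bis(benzyloxy)phenyl]-3,4-dihydro-2H-chromen-3-ol F4.
- TiCl4 (CH2Cl2, −78 to 0 °C) joins F3 with excess F4, selectively at C8 and anti to the 3-OH, to give 7,3',4',5'-tetra-O-benzylrobinetinidol-(4alpha,8)-5,7,3',4'-tetra-O-benzylcatechin F5.
- Hydrogenolysis (H2, Pd(OH)2/C, THF/MeOH) gives 10.

**Further compounds**
F1 | step 2 | (E)-1-[4-(benzyloxy)-2-[(triisopropylsilyl)oxy]phenyl]-3-[3,4,5-tris(benzyloxy)phenyl]prop-2-en-1-one | O=C(/C=C/c1cc(OCc2ccccc2)c(OCc2ccccc2)c(OCc2ccccc2)c1)c1ccc(OCc2ccccc2)cc1O[Si](C(C)C)(C(C)C)C(C)C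
F2 | step 2 | [4-(benzyloxy)-2-[(triisopropylsilyl)oxy]phenyl][(2R,3S)-3-[3,4,5-tris(benzyloxy)phenyl]oxiran-2-yl]methanone | O=C([C@@H]1O[C@H]1c1cc(OCc2ccccc2)c(OCc2ccccc2)c(OCc2ccccc2)c1)c1ccc(OCc2ccccc2)cc1O[Si](C(C)C)(C(C)C)C(C)C
F3 | step 3 | (2R,3S,4R)-7-(benzyloxy)-2-[3,4,5-tris(benzyloxy)phenyl]-3,4-dihydro-2H-chromene-3,4-diol | O(Cc1ccccc1)c1ccc2c(c1)O[C@H](c1cc(OCc3ccccc3)c(OCc3ccccc3)c(OCc3ccccc3)c1)[C@@H](O)[C@@H]2O
F4 | step 3 | (2R,3S)-5,7-bis(benzyloxy)-2-[3,4-bis(benzyloxy)phenyl]-3,4-dihydro-2H-chromen-3-ol (5,7,3',4'-tetra-O-benzyl-(+)-catechin) | O(Cc1ccccc1)c1cc(OCc3ccccc3)c2c(c1)O[C@H](c1ccc(OCc3ccccc3)c(OCc3ccccc3)c1)[C@@H](O)C2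
F5 | step 3 | 7,3',4',5'-tetra-O-benzylrobinetinidol-(4alpha,8)-5,7,3',4'-tetra-O-benzylcatechin (upper unit 2R,3S,4S; lower unit 2R,3S) | O(Cc1ccccc1)c1ccc2c(c1)O[C@H](c1cc(OCc3ccccc3)c(OCc3ccccc3)c(OCc3ccccc3)c1)[C@@H](O)[C@@H]2c1c(OCc3ccccc3)cc(OCc3ccccc3)c2c1O[C@H](c1ccc(OCc3ccccc3)c(OCc3ccccc3)c1)[C@@H](O)C2
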